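**Retrosynthetic overview**

1. The target is the 2,4-cis (2R,4R) flavan: benzo ring A (7-OH), pyran ring C (O1, C2, C3, C4), ring B (4-hydroxyphenyl) on C2, acylphloroglucinol ring D on C4. The last disconnections are the five benzyl ethers and the ring D–dodecanoyl bond (Friedel–Crafts).
2. C2–ring B and C2–H: aryllithium addition to a C2 lactone carbonyl, then hydride delivery to the C2 oxocarbenium ion anti to ring D, so C4 controls C2 (cis).
3. Feature used: C2 lies between O1 and C3. It can therefore be carbon monoxide inserted between the ring A phenol oxygen and the CH2 terminus (C3) of a 1,1-diarylethylene whose internal carbon becomes C4. An asymmetric palladium hydride cyclocarbonylation forms C2–C3 and O1–C2, closes ring C and sets C4 (R).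
4. The 1,1-diarylethylene (C3=C4 carrying rings A and D) comes from 2,4,6-tris(benzyloxy)phenyllithium and 1-[4-(benzyloxy)-2-hydroxyphenyl]ethanone, then dehydration.
5. Ring order: rings A, B and D are bought as arenes. Ring C is the only ring made (step 5); it is opened at O1–C2 in step 6 and closed again in step 7.

Key step: step 5

Assumption: which antipode of the diphosphine gives the 4R lactone cannot be predicted reliably; both antipodes are screened and the one giving 4R is used.
Remark: the two free positions of ring D are exchanged by rotation about the C4–ring D bond, so acylation at either gives the same compound.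
Remark: carbon monoxide (8) and dodecanoyl chloride (16) are numbered and stand on the Reactants lines of steps 5 and 8.

**Step 1**
Reactants: 1 phloroglucinol
Product: 2 1,3,5-tris(benzyloxy)benzene
Conditions: BnBr (3.3 equiv), K2CO3, DMF, 0 °C → rt
Reagents that add atoms: benzyl bromide, BrCc1ccccc1
Why: Williamson O-alkylation of the three phenoxides; C-benzylation of the phloroglucinol nucleus, the known competing process, is held down by the polar aprotic solvent and slow addition at low temperature, and the symmetric triether should crystallise.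

**Step 2**
Reactants: 2 1,3,5-tris(benzyloxy)benzene
Product: 3 2-bromo-1,3,5-tris(benzyloxy)benzene
Conditions: NBS (1.0 equiv), DMF, 0 °C
Reagents that add atoms: N-bromosuccinimide, O=C1CCC(=O)N1Br
Why: Electrophilic aromatic bromination of a triply activated arene whose three free positions are equivalent, so one equivalent of NBS at low temperature should stop at the monobromide.

**Step 3**
Reactants: 3 2-bromo-1,3,5-tris(benzyloxy)benzene; 4 1-[4-(benzyloxy)-2-hydroxyphenyl]ethanone
Product: 6 5-(benzyloxy)-2-{1-hydroxy-1-[2,4,6-tris(benzyloxy)phenyl]ethyl}phenol (racemic), via 2,4,6-tris(benzyloxy)phenyllithium 5 (not isolated)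
Conditions: 3 (2.3 equiv), n-BuLi (2.2 equiv), THF, −78 °C; then 4 (1.0 equiv), −78 → 0 °C; aq NH4Cl
Reagents that add atoms: none
Why: Bromine–lithium exchange gives aryllithium 5, held by its two ortho alkoxy groups, whose first equivalent deprotonates the phenol (returning 2, which is recovered and re-brominated) and whose second adds 1,2 to the lithium-chelated ketone carbonyl; the new carbinol centre is racemic and is erased in step 4.

**Step 4**
Reactants: 6 5-(benzyloxy)-2-{1-hydroxy-1-[2,4,6-tris(benzyloxy)phenyl]ethyl}phenol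
Product: 7 5-(benzyloxy)-2-{1-[2,4,6-tris(benzyloxy)phenyl]ethenyl}phenol
Conditions: PPTS (10 mol %), 4 Å MS, toluene, 60 °C
Reagents that add atoms: none
Why: Acid-catalysed E1 dehydration of a tertiary, doubly benzylic carbinol through a cation stabilised by both aryl rings (an ortho-quinone methide after loss of the phenol proton); the methyl group is the only source of a β-hydrogen, so a single alkene forms, and the weak acid avoids dimerisation of the electron-rich 1,1-diarylethylene.

**Step 5**
Reactants: 7 5-(benzyloxy)-2-{1-[2,4,6-tris(benzyloxy)phenyl]ethenyl}phenol; 8 carbon monoxide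
Product: 9 (4R)-7-(benzyloxy)-4-[2,4,6-tris(benzyloxy)phenyl]chroman-2-one
Conditions: Pd(OAc)2 (5 mol %), DTBM-SEGPHOS (6 mol %; the antipode that gives (4R)-9), CO (35 bar), H2 (7 bar), toluene, 90 °C
Reagents that add atoms: none
Why: Pd(OAc)2, the diphosphine and CO/H2 give a cationic hydride of divalent palladium, which adds across the 1,1-diarylethylene with hydrogen going to the diaryl carbon (C4) and palladium to the terminal CH2 (C3); CO then inserts into the primary Pd–C bond and the ring A phenol attacks the acylpalladium, releasing the lactone and returning the hydride. The closest known reaction type is the palladium-catalysed cyclocarbonylation of 2-(1-substituted vinyl)phenols to 4-substituted dihydrocoumarins, together with the asymmetric hydroalkoxycarbonylation of 1,1-disubstituted alkenes with chiral diphosphines. Ring C closes by 6-exo-trig acyl substitution (phenol oxygen on the acyl carbon, bond O1–C2) after CO insertion has made C2–C3. The C4 stereocentre is set when the hydride adds to one enantioface of the alkene inside the C2-symmetric ligand pocket, and the ligand antipode is chosen so that 4R results. The step needs anti-Markovnikov regiochemistry, secured by the fully substituted internal alkene carbon (a tertiary dibenzylic Pd–C bond flanked by three ortho substituents should not form), and enantioface discrimination, helped by the strong difference between the two aryl groups: ring D is 2,6-disubstituted and twisted out of the alkene plane, ring A carries the coordinating OH. A low H2 partial pressure limits simple hydrogenation of the alkene, the alkene cannot isomerise, and the absence of a Brønsted acid co-catalyst spares the electron-rich substrate.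

**Step 6**
Reactants: 9 (4R)-7-(benzyloxy)-4-[2,4,6-tris(benzyloxy)phenyl]chroman-2-one; 10 1-(benzyloxy)-4-bromobenzene
Product: 12 (3R)-1-[4-(benzyloxy)phenyl]-3-[4-(benzyloxy)-2-hydroxyphenyl]-3-[2,4,6-tris(benzyloxy)phenyl]propan-1-one, via 4-(benzyloxy)phenyllithium 11 (not isolated)
Conditions: 10, n-BuLi, THF, −78 °C; then added slowly (1.05 equiv) to 9, THF, −78 °C; aq NH4Cl at −78 °C
Reagents that add atoms: none
Why: Nucleophilic acyl addition of aryllithium 11 to the aryl ester carbonyl at −78 °C with the lactone in excess throughout, the same mono-addition used on lactones in C-aryl glycoside synthesis; 12 is the open-chain form, in ring–chain equilibrium with its cyclic hemiketal, and C4, which is not α to the carbonyl, is untouched.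

**Step 7**
Reactants: 12 (3R)-1-[4-(benzyloxy)phenyl]-3-[4-(benzyloxy)-2-hydroxyphenyl]-3-[2,4,6-tris(benzyloxy)phenyl]propan-1-one
Product: 15 (2R,4R)-7-(benzyloxy)-2-[4-(benzyloxy)phenyl]-4-[2,4,6-tris(benzyloxy)phenyl]chroman, via cyclic hemiketal 13 (not isolated), via C2 oxocarbenium ion 14 (not isolated)
Conditions: Et3SiH (4 equiv), BF3·OEt2 (2.5 equiv), CH2Cl2, −78 → −30 °C
Reagents that add atoms: none
Why: Ionic hydrogenation in which BF3·OEt2 closes 12 to hemiketal 13 (phenol oxygen onto the activated ketone, 6-exo-trig) and ionises it to oxocarbenium ion 14, and Et3SiH delivers hydride to C2 on the face anti to ring D at C4, which places ring B cis to ring D (both pseudo-equatorial, 2R from 4R); the low temperature keeps the acid from opening the benzylic C2–O1 bond of the product.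

**Step 8**
Reactants: 15 (2R,4R)-7-(benzyloxy)-2-[4-(benzyloxy)phenyl]-4-[2,4,6-tris(benzyloxy)phenyl]chroman; 16 dodecanoyl chloride
Product: 17 1-{2,4,6-tris(benzyloxy)-3-[(2R,4R)-7-(benzyloxy)-2-[4-(benzyloxy)phenyl]chroman-4-yl]phenyl}dodecan-1-one
Conditions: SnCl4 (1.2 equiv), CH2Cl2, −78 → −40 °C
Reagents that add atoms: none
Why: Friedel–Crafts acylation at the most nucleophilic position of the molecule, a ring D carbon ortho to two benzyloxy groups and para to the third (ring A has only two activating oxygens, ring B one); any benzyl ether ortho to the new ketone that SnCl4 removes is of no consequence, because all benzyl groups are cleaved in step 9.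

**Step 9**
Reactants: 17 1-{2,4,6-tris(benzyloxy)-3-[(2R,4R)-7-(benzyloxy)-2-[4-(benzyloxy)phenyl]chroman-4-yl]phenyl}dodecan-1-one
Product: 18 1-{2,4,6-trihydroxy-3-[(2R,4R)-7-hydroxy-2-(4-hydroxyphenyl)chroman-4-yl]phenyl}dodecan-1-one (CNP0293819.1)
Conditions: H2 (1 atm), Pd/C (10 wt %), EtOAc/MeOH, rt
Reagents that add atoms: none
Why: Hydrogenolysis of five benzyl ethers over palladium on carbon under neutral conditions; the hindered, hydrogen-bonded acylphloroglucinol ketone and the cyclic benzylic C2–O1 ether are expected to survive at 1 atm and room temperature, and neither stereocentre is affected.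

**Compound list**

1 | phloroglucinol (benzene-1,3,5-triol) | Oc1cc(O)cc(O)c1 | starting material
2 | 1,3,5-tris(benzyloxy)benzene | c1ccc(COc2cc(OCc3ccccc3)cc(OCc3ccccc3)c2)cc1 | intermediate
3 | 2-bromo-1,3,5-tris(benzyloxy)benzene | Brc1c(OCc2ccccc2)cc(OCc2ccccc2)cc1OCc1ccccc1 | intermediate
4 | 1-[4-(benzyloxy)-2-hydroxyphenyl]ethanone | CC(=O)c1ccc(OCc2ccccc2)cc1O | starting material
5 | 2,4,6-tris(benzyloxy)phenyllithium (not isolated) | [Li]c1c(OCc2ccccc2)cc(OCc2ccccc2)cc1OCc1ccccc1 | intermediate
6 | 5-(benzyloxy)-2-{1-hydroxy-1-[2,4,6-tris(benzyloxy)phenyl]ethyl}phenol (racemic) | CC(O)(c1ccc(OCc2ccccc2)cc1O)c1c(OCc2ccccc2)cc(OCc2ccccc2)cc1OCc1ccccc1 | intermediate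
7 | 5-(benzyloxy)-2-{1-[2,4,6-tris(benzyloxy)phenyl]ethenyl}phenol | C=C(c1ccc(OCc2ccccc2)cc1O)c1c(OCc2ccccc2)cc(OCc2ccccc2)cc1OCc1ccccc1 | intermediate
8 | carbon monoxide | [C-]#[O+] | starting material
9 | (4R)-7-(benzyloxy)-4-[2,4,6-tris(benzyloxy)phenyl]chroman-2-one | C(c1ccccc1)Oc1cc(OCc2ccccc2)c([C@@H]2CC(=O)Oc3cc(OCc4ccccc4)ccc32)c(OCc2ccccc2)c1 | intermediate
10 | 1-(benzyloxy)-4-bromobenzene | Brc1ccc(OCc2ccccc2)cc1 | starting material
11 | 4-(benzyloxy)phenyllithium (not isolated) | [Li]c1ccc(OCc2ccccc2)cc1 | intermediate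
12 | (3R)-1-[4-(benzyloxy)phenyl]-3-[4-(benzyloxy)-2-hydroxyphenyl]-3-[2,4,6-tris(benzyloxy)phenyl]propan-1-one | C(c1ccccc1)Oc1cc(OCc2ccccc2)c([C@H](CC(=O)c2ccc(OCc3ccccc3)cc2)c2ccc(OCc3ccccc3)cc2O)c(OCc2ccccc2)c1 | intermediate
13 | (4R)-7-(benzyloxy)-2-[4-(benzyloxy)phenyl]-4-[2,4,6-tris(benzyloxy)phenyl]chroman-2-ol (cyclic hemiketal, both C2 epimers, not isolated) | C(c1ccccc1)Oc1cc(OCc2ccccc2)c([C@@H]2CC(O)(c3ccc(OCc4ccccc4)cc3)Oc3cc(OCc4ccccc4)ccc32)c(OCc2ccccc2)c1 | intermediate
14 | (4R)-7-(benzyloxy)-2-[4-(benzyloxy)phenyl]-4-[2,4,6-tris(benzyloxy)phenyl]-3,4-dihydrochromenylium (C2 oxocarbenium ion, not isolated) | C(c1ccccc1)Oc1cc(OCc2ccccc2)c([C@@H]2CC(c3ccc(OCc4ccccc4)cc3)=[O+]c3cc(OCc4ccccc4)ccc32)c(OCc2ccccc2)c1 | intermediate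
15 | (2R,4R)-7-(benzyloxy)-2-[4-(benzyloxy)phenyl]-4-[2,4,6-tris(benzyloxy)phenyl]chroman (2,4-cis) | C(c1ccccc1)Oc1cc(OCc2ccccc2)c([C@@H]2C[C@H](c3ccc(OCc4ccccc4)cc3)Oc3cc(OCc4ccccc4)ccc32)c(OCc2ccccc2)c1 | intermediate
16 | dodecanoyl chloride | CCCCCCCCCCCC(=O)Cl | starting material
17 | 1-{2,4,6-tris(benzyloxy)-3-[(2R,4R)-7-(benzyloxy)-2-[4-(benzyloxy)phenyl]chroman-4-yl]phenyl}dodecan-1-one | CCCCCCCCCCCC(=O)c1c(OCc2ccccc2)cc(OCc2ccccc2)c([C@@H]2C[C@H](c3ccc(OCc4ccccc4)cc3)Oc3cc(OCc4ccccc4)ccc32)c1OCc1ccccc1 | intermediate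
18 | 1-{2,4,6-trihydroxy-3-[(2R,4R)-7-hydroxy-2-(4-hydroxyphenyl)chroman-4-yl]phenyl}dodecan-1-one | CCCCCCCCCCCC(=O)c1c(O)cc(O)c([C@@H]2C[C@H](c3ccc(O)cc3)Oc3cc(O)ccc32)c1O | target

**Step count and risks**

Total steps: 9. Longest linear sequence: 9 (1 → 2 → 3 → 6 → 7 → 9 → 12 → 15 → 17 → 18).

Steps most likely to fail:

**Step 5.** The hindered, tri-ortho-substituted alkene may turn over slowly, so that simple hydrogenation of the C=C bond takes over, or the catalyst may discriminate the two enantiofaces poorly.
- Fallback, setting out from 7: alkenyl C–H carboxylation with CO2 (Pd(OAc)2, Cs2CO3, CO2 1 atm, diglyme, 100 °C), a known lactonisation of 2-(1-arylvinyl)phenols, should give the coumarin 7-(benzyloxy)-4-[2,4,6-tris(benzyloxy)phenyl]-2H-chromen-2-one F1.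
- Copper hydride asymmetric conjugate reduction (Cu(OAc)2, DTBM-SEGPHOS antipode chosen for 4R, (EtO)2MeSiH, t-BuOH, toluene, 0 °C), known for 4-substituted coumarins, then sets C4 by hydride delivery to the preformed lactone and comes back to the route at 9.

**Step 6.** The tetrahedral adduct may collapse to the ketone during the addition, followed by a second aryl addition, and the aryllithium may enolise the lactone.
- Fallback, setting out from 9: aminolysis with MeNH(OMe)·HCl and AlMe3 (CH2Cl2, 0 °C → rt) should open the lactone to the Weinreb amide (3R)-3-[4-(benzyloxy)-2-hydroxyphenyl]-N-methoxy-N-methyl-3-[2,4,6-tris(benzyloxy)phenyl]propanamide F2.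
- Treatment with 11 (2.3 equiv, THF, −78 → 0 °C; the first equivalent is consumed by the phenol) adds the aryl group once through the stable chelate, and work-up comes back to the route at 12.

**Step 3.** The hindered aryllithium may enolise the methyl ketone while addition to the phenoxide-deactivated carbonyl is slow.
- Fallback, setting out from 4 and using 3: silylation (i-Pr3SiOTf, 2,6-lutidine, CH2Cl2) should give 1-[4-(benzyloxy)-2-{[tri(propan-2-yl)silyl]oxy}phenyl]ethanone F3.
- Condensation with TsNHNH2 (MeOH, 60 °C) gives N'-{1-[4-(benzyloxy)-2-{[tri(propan-2-yl)silyl]oxy}phenyl]ethylidene}-4-methylbenzenesulfonohydrazide F4.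
- Carbene cross-coupling of F4 with 3 (Pd2(dba)3, XPhos, LiOtBu, dioxane, 100 °C; migratory insertion of the palladium carbene, then β-hydride elimination), a known route to hindered 1,1-diarylethylenes, gives {5-(benzyloxy)-2-{1-[2,4,6-tris(benzyloxy)phenyl]ethenyl}phenoxy}tri(propan-2-yl)silane F5.
- Bu4NF (THF, 0 °C) removes the silyl group and comes back to the route at 7, bypassing steps 3 and 4.

**Further compounds**

F1 | step 5 | 7-(benzyloxy)-4-[2,4,6-tris(benzyloxy)phenyl]-2H-chromen-2-one | O=C1C=C(c2c(OCc3ccccc3)cc(OCc3ccccc3)cc2OCc2ccccc2)c2ccc(OCc3ccccc3)cc2O1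
F2 | step 6 | (3R)-3-[4-(benzyloxy)-2-hydroxyphenyl]-N-methoxy-N-methyl-3-[2,4,6-tris(benzyloxy)phenyl]propanamide | CON(C)C(=O)C[C@H](c1ccc(OCc2ccccc2)cc1O)c1c(OCc2ccccc2)cc(OCc2ccccc2)cc1OCc1ccccc1
F3 | step 3 | 1-[4-(benzyloxy)-2-{[tri(propan-2-yl)silyl]oxy}phenyl]ethanone | CC(=O)c1ccc(OCc2ccccc2)cc1O[Si](C(C)C)(C(C)C)C(C)C
F4 | step 3 | N'-{1-[4-(benzyloxy)-2-{[tri(propan-2-yl)silyl]oxy}phenyl]ethylidene}-4-methylbenzenesulfonohydrazide | CC(=NNS(=O)(=O)c1ccc(C)cc1)c1ccc(OCc2ccccc2)cc1O[Si](C(C)C)(C(C)C)C(C)C
F5 | step 3 | {5-(benzyloxy)-2-{1-[2,4,6-tris(benzyloxy)phenyl]ethenyl}phenoxy}tri(propan-2-yl)silane | C=C(c1ccc(OCc2ccccc2)cc1O[Si](C(C)C)(C(C)C)C(C)C)c1c(OCc2ccccc2)cc(OCc2ccccc2)cc1OCc1ccccc1
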